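**Retrosynthetic overview**
1. Target 29 is the ester of butenolide acid 23 (ring B) with the primary hydroxyl of diol diester 25 (ring A). Both halves come from one hydroxy lactone, 21: ring B by dehydration, the ring A partner by lactone opening.
2. Ring A locants used below: C1 carries CO2H (carboxyl carbon C2), C6 the alkenyl chain (first carbon C5), C7 the isopropyl group, C8 and C9 are CH2, C10 is the carbinol carbon carrying CH2O (C14).
3. Enabling feature: C1–C6 and C9–C10 are the two σ-bonds of a cyclohexene retron (C7=C8) in ring A, and C2 and C5 sit on the adjacent, trans-disposed C1 and C6. They can therefore be tied through an ester oxygen (temporary γ-lactone), giving the achiral trienal 8.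
4. Key disconnection C9–C10 (together with C1–C6): imidazolidinone-catalysed intramolecular Diels–Alder reaction of 8. Ring order: temporary lactone and ring A (step 7), lactone moved to C14 (step 9), butenolide of ring B (step 15).
5. C10–OH by enolate hydroxylation, C7 by hydroxyl-directed hydrogenation, side chain by Horner–Wadsworth–Emmons olefination of the C5 aldehyde; union by Yamaguchi esterification.

Key step: step 7

Remark: the sense of induction in step 7 is assumed to follow the benzyl-shielding model known for (E)-enals with this imidazolidinone; if it proved opposite, the mirror-image catalyst would be used.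

**Step 1**
Reactants: 1 ethyl 4-methyl-3-oxopentanoate
Product: 2 ethyl (2E)-4-methyl-3-{[(trifluoromethyl)sulfonyl]oxy}pent-2-enoate
Conditions: Tf2O, aq. Me4NOH, hexanes, 0 °C
Reagents that add atoms: trifluoromethanesulfonic anhydride, O=S(=O)(OS(=O)(=O)C(F)(F)F)C(F)(F)F
Why: O-triflation of the non-chelated (tetramethylammonium) enolate of a β-keto ester should give the (E)-enol triflate, with the ester trans to OTf (enol triflate formation).

**Step 2**
Reactants: 2 ethyl (2E)-4-methyl-3-{[(trifluoromethyl)sulfonyl]oxy}pent-2-enoate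
Product: 3 ethyl (2E)-3-(propan-2-yl)penta-2,4-dienoate
Conditions: CH2=CHSnBu3, Pd(PPh3)4 (5 mol %), LiCl, THF, 65 °C
Reagents that add atoms: tributyl(ethenyl)stannane, C=C[Sn](CCCC)(CCCC)CCCC
Why: Stille coupling of a vinyl triflate proceeds with retention of alkene geometry, placing the vinyl group trans to the ester.

**Step 3**
Reactants: 3 ethyl (2E)-3-(propan-2-yl)penta-2,4-dienoate
Product: 4 (2E)-3-(propan-2-yl)penta-2,4-dien-1-ol
Conditions: iBu2AlH, CH2Cl2, −78 °C; Rochelle salt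
Reagents that add atoms: none
Why: 1,2-reduction of a conjugated ester by diisobutylaluminium hydride gives the allylic alcohol without touching the diene.

**Step 4**
Reactants: 5 (2E)-4,4-dimethoxybut-2-enal
Product: 6 (2E)-4,4-dimethoxybut-2-enoic acid
Conditions: NaClO2, NaH2PO4, 2-methylbut-2-ene, t-BuOH/H2O, 0 °C
Reagents that add atoms: sodium chlorite, [Na+].[O-]Cl=O
Why: Pinnick oxidation converts the enal into the acid under buffered conditions that the deactivated γ-acetal should survive.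

**Step 5**
Reactants: 4 (2E)-3-(propan-2-yl)penta-2,4-dien-1-ol; 6 (2E)-4,4-dimethoxybut-2-enoic acid
Product: 7 (2E)-3-(propan-2-yl)penta-2,4-dien-1-yl (2E)-4,4-dimethoxybut-2-enoate
Conditions: EDC·HCl, DMAP, CH2Cl2, 0 °C to rt
Reagents that add atoms: none
Why: Steglich-type carbodiimide esterification joins diene and dienophile through the ester that will become the C2–O–C5 tether.

**Step 6**
Reactants: 7 (2E)-3-(propan-2-yl)penta-2,4-dien-1-yl (2E)-4,4-dimethoxybut-2-enoate
Product: 8 (2E)-3-(propan-2-yl)penta-2,4-dien-1-yl (2E)-4-oxobut-2-enoate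
Conditions: Amberlyst-15, acetone/H2O, rt
Reagents that add atoms: water, O
Why: Acid-catalysed acetal hydrolysis unveils the enal needed for iminium activation.

**Step 7**
Reactants: 8 (2E)-3-(propan-2-yl)penta-2,4-dien-1-yl (2E)-4-oxobut-2-enoate
Product: 11 (3aS,7S,7aS)-1-oxo-4-(propan-2-yl)-1,3,3a,6,7,7a-hexahydro-2-benzofuran-7-carbaldehyde, via substrate iminium ion 9 (not isolated), via cycloadduct iminium ion 10 (not isolated)
Conditions: (2S,5S)-5-benzyl-2-tert-butyl-3-methylimidazolidin-4-one·CF3CO2H (20 mol %), MeCN/H2O 95:5, 0.02 M, −20 to 4 °C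
Reagents that add atoms: none
Why: The imidazolidinone condenses with the aldehyde of 8 to give the (E)-iminium ion 9, whose LUMO-lowered alkene is attacked first at the carbon β to the iminium by the tethered diene terminus (C1–C6) and then closes ring A through the C9–C10 bond in an asynchronous endo intramolecular [4+2] cycloaddition; hydrolysis of 10 returns the catalyst. The closest known reaction type is the imidazolidinone-catalysed intramolecular Diels–Alder reaction of trienals (type 1), applied here to an ester-linked triene. The γ-lactone closes through the three-atom ester tether as the five-membered ring of a bicyclo[4.3.0] system, and ring A closes as the cyclohexene of the cycloaddition. The benzyl group of the catalyst shields one face of the iminium, so the diene adds to the other and fixes C1 absolutely; the (E)-dienophile puts the formyl group trans to the lactone carbonyl, and the (E)-diene in the endo transition state makes the ring fusion trans (C6) and places the formyl group at C10 cis to the lactone CH2. Regiochemistry (C1 to C6, C10 to C9) is enforced by the tether, chemoselective activation by iminium formation at the aldehyde and not the ester, and high dilution should suppress intermolecular cycloaddition.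

**Step 8**
Reactants: 11 (3aS,7S,7aS)-1-oxo-4-(propan-2-yl)-1,3,3a,6,7,7a-hexahydro-2-benzofuran-7-carbaldehyde
Product: 13 (3aS,7S,7aS)-7-hydroxy-1-oxo-4-(propan-2-yl)-1,3,3a,6,7,7a-hexahydro-2-benzofuran-7-carbaldehyde, via sodium enolate 12 (not isolated)
Conditions: NaN(SiMe3)2, THF, −78 °C; then 3-phenyl-2-(phenylsulfonyl)oxaziridine, −78 °C; AcOH
Reagents that add atoms: 3-phenyl-2-(phenylsulfonyl)oxaziridine, O=S(=O)(c1ccccc1)N1OC1c1ccccc1
Why: Davis hydroxylation of the aldehyde enolate (far more acidic than the lactone α-position) should occur by equatorial attack on the exocyclic enolate, putting the new C10–OH trans to the lactone carbonyl on C1 and leaving the formyl group axial and cis to it.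

**Step 9**
Reactants: 13 (3aS,7S,7aS)-7-hydroxy-1-oxo-4-(propan-2-yl)-1,3,3a,6,7,7a-hexahydro-2-benzofuran-7-carbaldehyde
Product: 15 (3aS,7S,7aS)-3a-hydroxy-7-(hydroxymethyl)-6-(propan-2-yl)-3a,4,7,7a-tetrahydro-2-benzofuran-1(3H)-one, via trans-lactone diol 14 (not isolated)
Conditions: NaBH4, EtOH, −20 °C; then DBU (0.1 equiv), CH2Cl2, rt
Reagents that add atoms: none
Why: Borohydride reduction gives the C14 carbinol, which lies cis to the lactone carbonyl and should translactonise to the less strained cis-fused γ-lactone, freeing the C5 hydroxymethyl group; no new stereocentre is formed.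

**Step 10**
Reactants: 15 (3aS,7S,7aS)-3a-hydroxy-7-(hydroxymethyl)-6-(propan-2-yl)-3a,4,7,7a-tetrahydro-2-benzofuran-1(3H)-one
Product: 16 (3aS,6R,7R,7aS)-3a-hydroxy-7-(hydroxymethyl)-6-(propan-2-yl)hexahydro-2-benzofuran-1(3H)-one
Conditions: H2 (1 atm), Crabtree's catalyst [Ir(cod)(PCy3)(py)]PF6 (5 mol %), CH2Cl2, 0 °C to rt
Reagents that add atoms: none
Why: Hydroxyl-directed hydrogenation: both hydroxyl groups lie on the face opposite the pseudo-axial lactone CH2, so hydrogen should add cis to the C5 hydroxymethyl group and set C7 with isopropyl trans to it.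

**Step 11**
Reactants: 16 (3aS,6R,7R,7aS)-3a-hydroxy-7-(hydroxymethyl)-6-(propan-2-yl)hexahydro-2-benzofuran-1(3H)-one
Product: 17 (3aS,6R,7R,7aS)-3a-hydroxy-1-oxo-6-(propan-2-yl)octahydro-2-benzofuran-7-carbaldehyde
Conditions: Dess–Martin periodinane, NaHCO3, CH2Cl2, 0 °C
Reagents that add atoms: none
Why: Dess–Martin oxidation takes the primary alcohol to the aldehyde and leaves the tertiary alcohol alone; the formyl group already sits equatorial, so C6 should not epimerise.

**Step 12**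
Reactants: 18 prop-2-en-1-yl 2-(diethoxyphosphoryl)acetate
Product: 19 prop-2-en-1-yl 2-(diethoxyphosphoryl)-3-hydroxypropanoate (racemic)
Conditions: aq. CH2O (1.0 equiv), K2CO3 (0.1 equiv), THF, 0 °C
Reagents that add atoms: formaldehyde, C=O
Why: Base-catalysed aldol-type hydroxymethylation of the phosphonoacetate, held at the mono-adduct by stoichiometry and temperature.

**Step 13**
Reactants: 19 prop-2-en-1-yl 2-(diethoxyphosphoryl)-3-hydroxypropanoate
Product: 20 prop-2-en-1-yl 3-{[tert-butyl(dimethyl)silyl]oxy}-2-(diethoxyphosphoryl)propanoate (racemic)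
Conditions: TBSCl, imidazole, DMF, 0 °C to rt
Reagents that add atoms: tert-butyl(chloro)dimethylsilane, CC(C)(C)[Si](C)(C)Cl
Why: Standard silylation of the primary alcohol.

**Step 14**
Reactants: 17 (3aS,6R,7R,7aS)-3a-hydroxy-1-oxo-6-(propan-2-yl)octahydro-2-benzofuran-7-carbaldehyde; 20 prop-2-en-1-yl 3-{[tert-butyl(dimethyl)silyl]oxy}-2-(diethoxyphosphoryl)propanoate
Product: 21 prop-2-en-1-yl (2E)-2-({[tert-butyl(dimethyl)silyl]oxy}methyl)-3-[(3aS,6R,7S,7aS)-3a-hydroxy-1-oxo-6-(propan-2-yl)octahydro-2-benzofuran-7-yl]prop-2-enoate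
Conditions: LiCl, DBU, MeCN, 0 °C to rt
Reagents that add atoms: none
Why: Horner–Wadsworth–Emmons olefination under Masamune–Roush conditions; an α-substituted phosphonoacetate with an α-branched aldehyde should give the (E)-alkene with the ring carbon trans to the ester.

**Step 15**
Reactants: 21 prop-2-en-1-yl (2E)-2-({[tert-butyl(dimethyl)silyl]oxy}methyl)-3-[(3aS,6R,7S,7aS)-3a-hydroxy-1-oxo-6-(propan-2-yl)octahydro-2-benzofuran-7-yl]prop-2-enoate
Product: 22 prop-2-en-1-yl (2E)-2-({[tert-butyl(dimethyl)silyl]oxy}methyl)-3-[(6R,7S)-1-oxo-6-(propan-2-yl)-1,3,4,5,6,7-hexahydro-2-benzofuran-7-yl]prop-2-enoate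
Conditions: Burgess reagent (MeO2CN–SO2NEt3 inner salt), THF, 50 °C
Reagents that add atoms: none
Why: Burgess syn-elimination of the tertiary alcohol with the cis ring-fusion hydrogen gives the conjugated butenolide of ring B.

**Step 16**
Reactants: 22 prop-2-en-1-yl (2E)-2-({[tert-butyl(dimethyl)silyl]oxy}methyl)-3-[(6R,7S)-1-oxo-6-(propan-2-yl)-1,3,4,5,6,7-hexahydro-2-benzofuran-7-yl]prop-2-enoate
Product: 23 (2E)-2-({[tert-butyl(dimethyl)silyl]oxy}methyl)-3-[(6R,7S)-1-oxo-6-(propan-2-yl)-1,3,4,5,6,7-hexahydro-2-benzofuran-7-yl]prop-2-enoic acid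
Conditions: Pd(PPh3)4 (5 mol %), morpholine, THF, rt
Reagents that add atoms: none
Why: Palladium-catalysed (π-allyl) deallylation with morpholine as allyl acceptor frees the acid without touching the silyl ether or butenolide.

**Step 17**
Reactants: 21 prop-2-en-1-yl (2E)-2-({[tert-butyl(dimethyl)silyl]oxy}methyl)-3-[(3aS,6R,7S,7aS)-3a-hydroxy-1-oxo-6-(propan-2-yl)octahydro-2-benzofuran-7-yl]prop-2-enoate
Product: 25 prop-2-en-1-yl (1S,2S,5R,6S)-6-[(1E)-2-({[tert-butyl(dimethyl)silyl]oxy}methyl)-3-oxo-3-(prop-2-en-1-yloxy)prop-1-en-1-yl]-2-hydroxy-2-(hydroxymethyl)-5-(propan-2-yl)cyclohexane-1-carboxylate, via lithium carboxylate 24 (not isolated)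
Conditions: LiOH·H2O (1.1 equiv), THF/H2O, 0 °C; concentrate; allyl bromide, DMF, 0 °C
Reagents that add atoms: lithium hydroxide, [Li+].[OH-]; allyl bromide, C=CCBr
Why: Saponification of the γ-lactone followed by O-alkylation of the carboxylate, never passing through the free hydroxy acid, should give the hydroxy ester, which is used at once.

**Step 18**
Reactants: 23 (2E)-2-({[tert-butyl(dimethyl)silyl]oxy}methyl)-3-[(6R,7S)-1-oxo-6-(propan-2-yl)-1,3,4,5,6,7-hexahydro-2-benzofuran-7-yl]prop-2-enoic acid; 25 prop-2-en-1-yl (1S,2S,5R,6S)-6-[(1E)-2-({[tert-butyl(dimethyl)silyl]oxy}methyl)-3-oxo-3-(prop-2-en-1-yloxy)prop-1-en-1-yl]-2-hydroxy-2-(hydroxymethyl)-5-(propan-2-yl)cyclohexane-1-carboxylate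
Product: 27 prop-2-en-1-yl (1S,2S,5R,6S)-6-[(1E)-2-({[tert-butyl(dimethyl)silyl]oxy}methyl)-3-oxo-3-(prop-2-en-1-yloxy)prop-1-en-1-yl]-2-({[(2E)-2-({[tert-butyl(dimethyl)silyl]oxy}methyl)-3-[(6R,7S)-1-oxo-6-(propan-2-yl)-1,3,4,5,6,7-hexahydro-2-benzofuran-7-yl]prop-2-enoyl]oxy}methyl)-2-hydroxy-5-(propan-2-yl)cyclohexane-1-carboxylate, via mixed anhydride 26 (not isolated)
Conditions: 2,4,6-trichlorobenzoyl chloride, Et3N, THF, rt; then 25, DMAP, toluene, rt
Reagents that add atoms: none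
Why: Yamaguchi esterification should acylate only the primary C14 hydroxyl, the tertiary C10 hydroxyl being inert.

**Step 19**
Reactants: 27 (fully protected dimer, name as in step 18)
Product: 28 prop-2-en-1-yl (1S,2S,5R,6S)-2-hydroxy-6-[(1E)-2-(hydroxymethyl)-3-oxo-3-(prop-2-en-1-yloxy)prop-1-en-1-yl]-2-({[(2E)-2-(hydroxymethyl)-3-[(6R,7S)-1-oxo-6-(propan-2-yl)-1,3,4,5,6,7-hexahydro-2-benzofuran-7-yl]prop-2-enoyl]oxy}methyl)-5-(propan-2-yl)cyclohexane-1-carboxylate
Conditions: HF·pyridine, pyridine, THF, 0 °C to rt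
Reagents that add atoms: none
Why: Buffered fluoride desilylation removes both primary silyl ethers and should leave all esters in place.

**Step 20**
Reactants: 28 (bis-allyl ester, name as in step 19)
Product: 29 (1S,2S,5R,6S)-6-[(1E)-2-carboxy-3-hydroxyprop-1-en-1-yl]-2-hydroxy-2-({[(2E)-2-(hydroxymethyl)-3-[(6R,7S)-1-oxo-6-(propan-2-yl)-1,3,4,5,6,7-hexahydro-2-benzofuran-7-yl]prop-2-enoyl]oxy}methyl)-5-(propan-2-yl)cyclohexane-1-carboxylic acid (target)
Conditions: Pd(PPh3)4 (10 mol %), morpholine, THF, rt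
Reagents that add atoms: none
Why: Neutral palladium-catalysed deallylation releases both carboxylic acids without cleaving the inter-unit ester or the butenolide.

**Compound list**
1 | ethyl 4-methyl-3-oxopentanoate | CCOC(=O)CC(=O)C(C)C | starting material
2 | ethyl (2E)-4-methyl-3-{[(trifluoromethyl)sulfonyl]oxy}pent-2-enoate | CCOC(=O)/C=C(/OS(=O)(=O)C(F)(F)F)C(C)C | intermediate
3 | ethyl (2E)-3-(propan-2-yl)penta-2,4-dienoate | CCOC(=O)/C=C(/C=C)C(C)C | intermediate
4 | (2E)-3-(propan-2-yl)penta-2,4-dien-1-ol | OC/C=C(/C=C)C(C)C | intermediate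
5 | (2E)-4,4-dimethoxybut-2-enal | COC(OC)/C=C/C=O | starting material
6 | (2E)-4,4-dimethoxybut-2-enoic acid | COC(OC)/C=C/C(=O)O | intermediate
7 | (2E)-3-(propan-2-yl)penta-2,4-dien-1-yl (2E)-4,4-dimethoxybut-2-enoate | COC(OC)/C=C/C(=O)OC/C=C(/C=C)C(C)C | intermediate
8 | (2E)-3-(propan-2-yl)penta-2,4-dien-1-yl (2E)-4-oxobut-2-enoate | O=C/C=C/C(=O)OC/C=C(/C=C)C(C)C | intermediate
9 | iminium trifluoroacetate of 8 with the (2S,5S)-imidazolidinone | O=C(/C=C/C=[N+]1[C@@H](Cc2ccccc2)C(=O)N(C)[C@H]1C(C)(C)C)OC/C=C(/C=C)C(C)C.[O-]C(=O)C(F)(F)F | intermediate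
10 | iminium trifluoroacetate of 11 with the (2S,5S)-imidazolidinone | C(=[N+]1[C@@H](Cc2ccccc2)C(=O)N(C)[C@H]1C(C)(C)C)[C@H]3CC=C(C(C)C)[C@H]4COC(=O)[C@H]34.[O-]C(=O)C(F)(F)F | intermediate
11 | (3aS,7S,7aS)-1-oxo-4-(propan-2-yl)-1,3,3a,6,7,7a-hexahydro-2-benzofuran-7-carbaldehyde | O=C[C@H]1CC=C(C(C)C)[C@H]2COC(=O)[C@H]12 | intermediate
12 | sodium enolate of 11 | [Na+].[O-]C=C1CC=C(C(C)C)[C@H]2COC(=O)[C@H]12 | intermediate
13 | (3aS,7S,7aS)-7-hydroxy-1-oxo-4-(propan-2-yl)-1,3,3a,6,7,7a-hexahydro-2-benzofuran-7-carbaldehyde | O=C[C@]1(O)CC=C(C(C)C)[C@H]2COC(=O)[C@H]12 | intermediate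
14 | (3aS,7S,7aS)-7-hydroxy-7-(hydroxymethyl)-4-(propan-2-yl)-3a,6,7,7a-tetrahydro-2-benzofuran-1(3H)-one | OC[C@]1(O)CC=C(C(C)C)[C@H]2COC(=O)[C@H]12 | intermediate
15 | (3aS,7S,7aS)-3a-hydroxy-7-(hydroxymethyl)-6-(propan-2-yl)-3a,4,7,7a-tetrahydro-2-benzofuran-1(3H)-one | CC(C)C1=CC[C@@]2(O)COC(=O)[C@H]2[C@@H]1CO | intermediate
16 | (3aS,6R,7R,7aS)-3a-hydroxy-7-(hydroxymethyl)-6-(propan-2-yl)hexahydro-2-benzofuran-1(3H)-one | CC(C)[C@H]1CC[C@@]2(O)COC(=O)[C@H]2[C@@H]1CO | intermediate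
17 | (3aS,6R,7R,7aS)-3a-hydroxy-1-oxo-6-(propan-2-yl)octahydro-2-benzofuran-7-carbaldehyde | CC(C)[C@H]1CC[C@@]2(O)COC(=O)[C@H]2[C@@H]1C=O | intermediate
18 | prop-2-en-1-yl 2-(diethoxyphosphoryl)acetate | C=CCOC(=O)CP(=O)(OCC)OCC | starting material
19 | prop-2-en-1-yl 2-(diethoxyphosphoryl)-3-hydroxypropanoate | C=CCOC(=O)C(CO)P(=O)(OCC)OCC | intermediate
20 | prop-2-en-1-yl 3-{[tert-butyl(dimethyl)silyl]oxy}-2-(diethoxyphosphoryl)propanoate | C=CCOC(=O)C(CO[Si](C)(C)C(C)(C)C)P(=O)(OCC)OCC | intermediate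
21 | prop-2-en-1-yl (2E)-2-({[tert-butyl(dimethyl)silyl]oxy}methyl)-3-[(3aS,6R,7S,7aS)-3a-hydroxy-1-oxo-6-(propan-2-yl)octahydro-2-benzofuran-7-yl]prop-2-enoate | CC(C)[C@H]1CC[C@@]2(O)COC(=O)[C@H]2[C@@H]1/C=C(\CO[Si](C)(C)C(C)(C)C)C(=O)OCC=C | intermediate
22 | prop-2-en-1-yl (2E)-2-({[tert-butyl(dimethyl)silyl]oxy}methyl)-3-[(6R,7S)-1-oxo-6-(propan-2-yl)-1,3,4,5,6,7-hexahydro-2-benzofuran-7-yl]prop-2-enoate | C=CCOC(=O)/C(=C/[C@H]1C2=C(CC[C@@H]1C(C)C)COC2=O)CO[Si](C)(C)C(C)(C)C | intermediate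
23 | (2E)-2-({[tert-butyl(dimethyl)silyl]oxy}methyl)-3-[(6R,7S)-1-oxo-6-(propan-2-yl)-1,3,4,5,6,7-hexahydro-2-benzofuran-7-yl]prop-2-enoic acid | OC(=O)/C(=C/[C@H]1C2=C(CC[C@@H]1C(C)C)COC2=O)CO[Si](C)(C)C(C)(C)C | intermediate
24 | lithium (1S,2S,5R,6S)-6-[(1E)-2-({[tert-butyl(dimethyl)silyl]oxy}methyl)-3-oxo-3-(prop-2-en-1-yloxy)prop-1-en-1-yl]-2-hydroxy-2-(hydroxymethyl)-5-(propan-2-yl)cyclohexane-1-carboxylate | CC(C)[C@H]1CC[C@@](O)(CO)[C@@H](C(=O)[O-])[C@@H]1/C=C(\CO[Si](C)(C)C(C)(C)C)C(=O)OCC=C.[Li+] | intermediate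
25 | prop-2-en-1-yl (1S,2S,5R,6S)-6-[(1E)-2-({[tert-butyl(dimethyl)silyl]oxy}methyl)-3-oxo-3-(prop-2-en-1-yloxy)prop-1-en-1-yl]-2-hydroxy-2-(hydroxymethyl)-5-(propan-2-yl)cyclohexane-1-carboxylate | CC(C)[C@H]1CC[C@@](O)(CO)[C@@H](C(=O)OCC=C)[C@@H]1/C=C(\CO[Si](C)(C)C(C)(C)C)C(=O)OCC=C | intermediate
26 | mixed anhydride of 23 with 2,4,6-trichlorobenzoic acid | O=C(OC(=O)c1c(Cl)cc(Cl)cc1Cl)/C(=C/[C@H]1C2=C(CC[C@@H]1C(C)C)COC2=O)CO[Si](C)(C)C(C)(C)C | intermediate
27 | bis(allyl ester) bis(TBS ether) of 29 (full name in step 18) | CC(C)[C@H]1CC[C@@](O)(COC(=O)/C(=C/[C@H]2C3=C(CC[C@@H]2C(C)C)COC3=O)CO[Si](C)(C)C(C)(C)C)[C@@H](C(=O)OCC=C)[C@@H]1/C=C(\CO[Si](C)(C)C(C)(C)C)C(=O)OCC=C | intermediate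
28 | bis(allyl ester) of 29 (full name in step 19) | CC(C)[C@H]1CC[C@@](O)(COC(=O)/C(=C/[C@H]2C3=C(CC[C@@H]2C(C)C)COC3=O)CO)[C@@H](C(=O)OCC=C)[C@@H]1/C=C(\CO)C(=O)OCC=C | intermediate
29 | (1S,2S,5R,6S)-6-[(1E)-2-carboxy-3-hydroxyprop-1-en-1-yl]-2-hydroxy-2-({[(2E)-2-(hydroxymethyl)-3-[(6R,7S)-1-oxo-6-(propan-2-yl)-1,3,4,5,6,7-hexahydro-2-benzofuran-7-yl]prop-2-enoyl]oxy}methyl)-5-(propan-2-yl)cyclohexane-1-carboxylic acid | CC(C)[C@H]1CC[C@@](O)(COC(=O)/C(=C/[C@H]2C3=C(CC[C@@H]2C(C)C)COC3=O)CO)[C@@H](C(=O)O)[C@@H]1/C=C(\CO)C(=O)O | target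

**Totals**
Total step count: 20. Longest linear sequence: 16 steps (1–3, 5–11, 14–16, 18–20).

**Steps most likely to fail**

Step 7. The ester tether must reach its unfavourable s-cis rotamer before cyclisation, so ring closure may be slow and intermolecular cycloaddition or conjugate addition of the amine catalyst may take over. The fallback keeps the tether but uses auxiliary-controlled Lewis-acid activation; it sets out from 4 and comes back at 11. Alcohol 4 is acylated with excess fumaryl chloride to the mono-acid chloride (2E)-3-(propan-2-yl)penta-2,4-dien-1-yl (2E)-4-chloro-4-oxobut-2-enoate F1. F1 is coupled with the lithium salt of (4S)-4-benzyl-1,3-oxazolidin-2-one to give the triene imide (2E)-3-(propan-2-yl)penta-2,4-dien-1-yl (2E)-4-[(4S)-4-benzyl-2-oxo-1,3-oxazolidin-3-yl]-4-oxobut-2-enoate F2. Me2AlCl in CH2Cl2 at −30 °C (chelated N-acyloxazolidinone, diene anti to the benzyl group, imide endo) should give the cycloadduct (4S)-4-benzyl-3-{[(3aS,7S,7aS)-1-oxo-4-(propan-2-yl)-1,3,3a,6,7,7a-hexahydro-2-benzofuran-7-yl]carbonyl}-1,3-oxazolidin-2-one F3. LiBH4 cleaves the imide to (3aS,7S,7aR)-7-(hydroxymethyl)-4-(propan-2-yl)-3a,6,7,7a-tetrahydro-2-benzofuran-1(3H)-one F4, and Dess–Martin oxidation returns 11.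

Step 8. The oxaziridine may attack the exocyclic enolate with poor facial selectivity, and the aldehyde enolate may self-condense. The fallback reverses the order of bond construction at C10, so that an electrophile preferring the other face now gives the right centre; it sets out from 11 and comes back at 16. Crossed aldol reaction of 11 with aqueous formaldehyde and K2CO3 introduces C14 as CH2OH, which translactonises to (3aS,7S,7aS)-7-(hydroxymethyl)-1-oxo-6-(propan-2-yl)-3,4,7,7a-tetrahydro-2-benzofuran-3a(1H)-carbaldehyde F5. Hydroxyl-directed hydrogenation with Crabtree's catalyst [Ir(cod)(PCy3)(py)]PF6 gives (3aS,6R,7R,7aS)-7-(hydroxymethyl)-1-oxo-6-(propan-2-yl)hexahydro-2-benzofuran-3a(1H)-carbaldehyde F6. Baeyer–Villiger oxidation of the quaternary aldehyde (m-chloroperbenzoic acid, NaHCO3; tertiary alkyl migration with retention) gives (3aS,6R,7R,7aS)-7-(hydroxymethyl)-1-oxo-6-(propan-2-yl)hexahydro-2-benzofuran-3a(1H)-yl formate F7, and K2CO3/MeOH cleaves the formate to 16.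

Step 18. The γ-hydroxy ester 25 may relactonise under the basic acyl-transfer conditions before its primary hydroxyl is acylated. The fallback activates the alcohol instead of the acid under neutral conditions: Mitsunobu esterification of 25 with 23 (PPh3, diisopropyl azodicarboxylate, toluene, 0 °C). It sets out from 23 and 25 and comes back at 27, and makes no new compound.

**Further compounds**
F1 | step 7 | (2E)-3-(propan-2-yl)penta-2,4-dien-1-yl (2E)-4-chloro-4-oxobut-2-enoate | O=C(Cl)/C=C/C(=O)OC/C=C(/C=C)C(C)C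
F2 | step 7 | (2E)-3-(propan-2-yl)penta-2,4-dien-1-yl (2E)-4-[(4S)-4-benzyl-2-oxo-1,3-oxazolidin-3-yl]-4-oxobut-2-enoate | O=C(/C=C/C(=O)N1[C@@H](Cc2ccccc2)COC1=O)OC/C=C(/C=C)C(C)C
F3 | step 7 | (4S)-4-benzyl-3-{[(3aS,7S,7aS)-1-oxo-4-(propan-2-yl)-1,3,3a,6,7,7a-hexahydro-2-benzofuran-7-yl]carbonyl}-1,3-oxazolidin-2-one | O=C([C@H]1CC=C(C(C)C)[C@H]2COC(=O)[C@H]12)N1[C@@H](Cc2ccccc2)COC1=O
F4 | step 7 | (3aS,7S,7aR)-7-(hydroxymethyl)-4-(propan-2-yl)-3a,6,7,7a-tetrahydro-2-benzofuran-1(3H)-one | OC[C@H]1CC=C(C(C)C)[C@H]2COC(=O)[C@H]12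
F5 | step 8 | (3aS,7S,7aS)-7-(hydroxymethyl)-1-oxo-6-(propan-2-yl)-3,4,7,7a-tetrahydro-2-benzofuran-3a(1H)-carbaldehyde | CC(C)C1=CC[C@@]2(C=O)COC(=O)[C@H]2[C@@H]1CO
F6 | step 8 | (3aS,6R,7R,7aS)-7-(hydroxymethyl)-1-oxo-6-(propan-2-yl)hexahydro-2-benzofuran-3a(1H)-carbaldehyde | CC(C)[C@H]1CC[C@@]2(C=O)COC(=O)[C@H]2[C@@H]1CO
F7 | step 8 | (3aS,6R,7R,7aS)-7-(hydroxymethyl)-1-oxo-6-(propan-2-yl)hexahydro-2-benzofuran-3a(1H)-yl formate | CC(C)[C@H]1CC[C@@]2(OC=O)COC(=O)[C@H]2[C@@H]1CO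
F0 | step 18 | none | none
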